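The route rests on cutting the C8–C9 bond of the carbocycle C5–C6–C7–C8–C9–C10, whose quaternary C10 carries methyl and vinyl: C9 and the C10 vinyl are traced back to the two arms of a methyl divinyl carbon. A chiral molybdenum alkylidene closes one of these diastereotopic vinyl groups onto the methylene of a C8 silyl enol ether, forming C8=C9, the six-membered ring and the C10 stereocentre in one operation. The precursor is a trans-4,5-disubstituted γ-butyrolactone (C6, C7) bearing the enol ether on C7 and the isopropenyl/divinyl chain on C6; the enol ether is carried as its tert-butyldimethylsilyl ether so that it can be purified free of ketone before meeting the catalyst.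

Key step: step 9

Numbering used: C10 is the quaternary carbon, C5 the CH carrying isopropenyl, C6 the CH bound to the lactone oxygen, C7 the ring-fusion CH, C8 the CH bound to the ester oxygen, C9 the ring CH2; C11, C12 and C13 are the lactone α-carbon, its carbonyl carbon and the exocyclic methylene carbon.

Assumption: the sense of induction of the chiral controller in step 3 is assigned by analogy; the (S,S)-bromoborane is written as the matched one, and its antipode would be used, with nothing else changed, if the opposite sense is met. Step 9 is written for the aryloxide enantiomer that gives 14.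

Step 1
Reactants: 1 (2E)-3-methylpent-2-en-4-yn-1-ol
Product: 2 (2E)-3-methylpenta-2,4-dien-1-ol
Conditions: H2 (1 atm), Pd/CaCO3 poisoned with Pb(OAc)2 (Lindlar catalyst), quinoline, EtOAc–hexane, 0 °C, stopped after 1 equiv H2
Reagents that add atoms: none
Why: Lindlar semi-hydrogenation stops at the alkene because the terminal alkyne binds the poisoned palladium surface far more strongly than the diene that is formed.

Step 2
Reactants: 2 (2E)-3-methylpenta-2,4-dien-1-ol; 3 3-methylbut-3-enoic acid
Product: 4 (2E)-3-methylpenta-2,4-dien-1-yl 3-methylbut-3-enoate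
Conditions: EDC·HCl, DMAP (5 mol %), CH2Cl2, 0 °C
Reagents that add atoms: none
Why: Steglich esterification of a primary allylic alcohol, with low DMAP loading and low temperature so that the β,γ-unsaturated acyl unit does not drift into conjugation.

Step 3
Reactants: 4 (2E)-3-methylpenta-2,4-dien-1-yl 3-methylbut-3-enoate
Product: 6 (2R)-3-ethenyl-3-methyl-2-(prop-1-en-2-yl)pent-4-enoic acid, via boron ketene acetal 5 (not isolated)
Conditions: (4S,5S)-2-bromo-1,3-bis{[3,5-bis(trifluoromethyl)phenyl]sulfonyl}-4,5-diphenyl-1,3,2-diazaborolidine (1.2 equiv, prepared beforehand from the bis-sulfonamide and BBr3), Et3N, toluene–hexane, −78 °C, then −20 → 4 °C; aqueous work-up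
Reagents that add atoms: none
Why: Enantioselective Ireland–Claisen rearrangement in which the C2-symmetric diazaborolidine fixes the ketene acetal geometry and shields one face of the chair transition state so that C5 is formed R, while C10 needs no control because it ends with two identical vinyl groups.

Step 4
Reactants: 6 (2R)-3-ethenyl-3-methyl-2-(prop-1-en-2-yl)pent-4-enoic acid
Product: 7 (2R)-3-ethenyl-3-methyl-2-(prop-1-en-2-yl)pent-4-en-1-ol
Conditions: LiAlH4, Et2O, 0 → 25 °C; aqueous work-up
Reagents that add atoms: none
Why: Hydride reduction of the carboxylic acid to the primary alcohol, in which the lithium carboxylate formed first is not enolised, so C5 is untouched.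

Step 5
Reactants: 7 (2R)-3-ethenyl-3-methyl-2-(prop-1-en-2-yl)pent-4-en-1-ol
Product: 8 (2R)-3-ethenyl-3-methyl-2-(prop-1-en-2-yl)pent-4-enal
Conditions: Dess–Martin periodinane, NaHCO3, CH2Cl2, 0 °C; crude aldehyde used at once
Reagents that add atoms: none
Why: Dess–Martin oxidation under buffered, non-basic conditions should give the β,γ-unsaturated aldehyde without enolisation, so the C5 centre is kept and the isopropenyl double bond stays out of conjugation.

Step 6
Reactants: 9 methyl levulinate
Product: 10 methyl (3Z)-4-[(trimethylsilyl)oxy]pent-3-enoate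
Conditions: Me3SiCl, NaI, Et3N, MeCN, 25 °C; distillation
Reagents that add atoms: chlorotrimethylsilane C[Si](C)(C)Cl
Why: Thermodynamic enol silylation by iodotrimethylsilane formed in situ gives the more substituted, Z-configured enol ether, which makes C7 the nucleophilic carbon of the levulinate.

Step 7
Reactants: 8 (2R)-3-ethenyl-3-methyl-2-(prop-1-en-2-yl)pent-4-enal; 10 methyl (3Z)-4-[(trimethylsilyl)oxy]pent-3-enoate
Product: 12 (4R,5S)-4-acetyl-5-[(3R)-4-ethenyl-2,4-dimethylhexa-1,5-dien-3-yl]oxolan-2-one, via aldol adduct 11 (not isolated)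
Conditions: BF3·OEt2, CH2Cl2, −78 °C; aq. NaHCO3; then PPTS (cat.), CH2Cl2, 25–40 °C
Reagents that add atoms: none
Why: Mukaiyama aldol addition followed by acid-catalysed γ-lactonisation, in which the enol silane attacks the BF3-bound aldehyde anti to the bulky C10 carbon (Felkin–Anh) to set C6, the open antiperiplanar transition state of the Z-enol silane should favour the syn adduct at C7, and the syn γ-hydroxy ester closes to the trans-4,5-disubstituted lactone, any cis-lactone being removed by chromatography.

Step 8
Reactants: 12 (4R,5S)-4-acetyl-5-[(3R)-4-ethenyl-2,4-dimethylhexa-1,5-dien-3-yl]oxolan-2-one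
Product: 13 (4R,5S)-4-{1-[(tert-butyldimethylsilyl)oxy]ethenyl}-5-[(3R)-4-ethenyl-2,4-dimethylhexa-1,5-dien-3-yl]oxolan-2-one
Conditions: TBSOTf, Et3N, CH2Cl2, −78 → −20 °C; chromatography on Et3N-deactivated SiO2
Reagents that add atoms: tert-butyldimethylsilyl trifluoromethanesulfonate CC(C)(C)[Si](C)(C)OS(=O)(=O)C(F)(F)F
Why: Soft enolisation–silylation (silyl triflate and amine) of the methyl ketone takes place at the unhindered methyl group and not at the tertiary C7–H or the lactone CH2, giving the kinetic 2-silyloxy-1-alkene without touching C7.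

Step 9
Reactants: 13 (4R,5S)-4-{1-[(tert-butyldimethylsilyl)oxy]ethenyl}-5-[(3R)-4-ethenyl-2,4-dimethylhexa-1,5-dien-3-yl]oxolan-2-one
Product: 14 (3aR,6R,7R,7aS)-4-[(tert-butyldimethylsilyl)oxy]-6-ethenyl-6-methyl-7-(prop-1-en-2-yl)-3a,6,7,7a-tetrahydro-1-benzofuran-2(3H)-one
Conditions: Mo(N-2,6-i-Pr2C6H3)(CHCMe2Ph)(2,5-Me2NC4H2)2 (5 mol %) and 3,3'-dibromo-2'-(tert-butyldimethylsilyloxy)-5,5',6,6',7,7',8,8'-octahydro-1,1'-binaphthalen-2-ol (5 mol %, the enantiomer that furnishes 14), giving Mo(N-2,6-i-Pr2C6H3)(CHCMe2Ph)(2,5-Me2NC4H2)(OAr*) in situ; C6H6 (0.01 M), 22 °C, N2, vessel vented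
Reagents that add atoms: none
Why: The hexavalent molybdenum monoaryloxide pyrrolide alkylidene takes up one C10 vinyl group by [2+2] cycloaddition–cycloreversion, the tethered C9 alkylidene then adds across the enol ether C=CH2, and collapse of the molybdacyclobutane releases the C8=C9 enol ether and a methylidene that turns over with loss of ethene. The closest known reactions are stereoselective ring-closing metathesis that distinguishes two vinyl groups on a quaternary carbon with this catalyst class, and ring-closing metathesis of silyl enol ethers to cyclic silyl enol ethers. The carbocycle C5–C10 is closed as a cyclohexene by union of a monosubstituted with a 1,1-disubstituted alkene through a chair-like transition state, trans-fused to the lactone whose C6 and C7 arms are already held gauche. C10 is set by the stereogenic molybdenum centre with its chiral aryloxide, which, together with the equatorial C5 isopropenyl group, should select the vinyl group whose closure leaves methyl axial and the remaining vinyl equatorial; exchange of the alkylidene between the two vinyl groups through ethene makes the cyclisation the selecting event. Chemoselectivity is secured by the substrate, since the isopropenyl group could only close a four-membered ring or a tetrasubstituted cyclopentene, and high dilution suppresses cross-metathesis.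

Step 10
Reactants: 14 bicyclic lactone with the C8 silyl enol ether
Product: 16 C11-(dimethylaminomethyl) derivative of 14 (Mannich base; CH2NMe2 on C11 anti to C8), via lithium lactone enolate 15 (not isolated)
Conditions: LiN(i-Pr)2, THF, −78 °C; CH2=NMe2+ I− (Eschenmoser's salt), −78 → 0 °C
Reagents that add atoms: N,N-dimethylmethylideneammonium iodide C=[N+](C)C.[I-]
Why: Mannich alkylation of the lithium lactone enolate with Eschenmoser's salt installs C13 as a masked methylene, the enol ether carbon C9 next to quaternary C10 being too hindered to compete, and the new C11 centre (aminomethyl expected anti to C8) is erased in step 13.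

Step 11
Reactants: 16 Mannich base with the C8 silyl enol ether
Product: 17 C8 ketone (trans-fused 8-oxo lactone carrying CH2NMe2 on C11)
Conditions: AcOH–H2O–THF (3:1:1), 0 → 25 °C; cold aq. NaHCO3 work-up; used at once
Reagents that add atoms: none
Why: Acid hydrolysis of the silyl enol ether (protonation at C9, then loss of silicon) frees the C8 ketone under buffered acidic conditions in which the β-acyloxy ketone should neither eliminate the lactone oxygen nor epimerise at C7.

Step 12
Reactants: 17 C8 ketone
Product: 18 axial C8 alcohol (8-OH cis to the C10 methyl; C8 epimer of the target configuration)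
Conditions: LiBH(s-Bu)3 (L-Selectride), THF, −78 °C; AcOH quench at −78 °C; acid–base extraction
Reagents that add atoms: none
Why: Reduction with a bulky trialkylborohydride, in which the axial trajectory at C8 is blocked by the axial C10 methyl group so that hydride arrives equatorially and gives the axial alcohol, while the Mannich base keeps C11–C13 safe from conjugate reduction and the cold acidic quench keeps the alkoxide from attacking the lactone.

Step 13
Reactants: 18 axial C8 alcohol with CH2NMe2 on C11
Product: 20 8-epi hydroxy α-methylene lactone (axial 8-OH and C11=C13), via trimethylammonium iodide 19 (not isolated)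
Conditions: MeI, THF, 25 °C; then aq. NaHCO3, EtOAc, 25 °C
Reagents that add atoms: none
Why: Exhaustive N-methylation followed by E1cB (Hofmann-type) loss of trimethylamine across C11–C13 completes the Eschenmoser methylenation of the lactone under conditions too weakly basic to disturb the free C8 alcohol.

Step 14
Reactants: 21 but-2-yne-1,4-diol
Product: 22 (2E)-2-(tributylstannyl)but-2-ene-1,4-diol
Conditions: Bu3SnH, PdCl2(PPh3)2 (2 mol %), THF, 25 °C
Reagents that add atoms: tributylstannane CCCC[SnH](CCCC)CCCC
Why: Palladium-catalysed hydrostannation adds hydrogen and tin syn across the symmetrical alkyne, so the two hydroxymethyl groups end up cis, which is the geometry the side chain needs.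

Step 15
Reactants: 22 (2E)-2-(tributylstannyl)but-2-ene-1,4-diol
Product: 23 tributyl(2,2-dimethyl-4,7-dihydro-1,3-dioxepin-5-yl)stannane
Conditions: 2,2-dimethoxypropane, PPTS (cat.), CH2Cl2, 25 °C
Reagents that add atoms: 2,2-dimethoxypropane COC(C)(C)OC
Why: Transacetalisation to the seven-membered acetonide, possible only for the cis diol, masks both hydroxyl groups and locks the alkene geometry, the weak acid being too mild for protodestannylation.

Step 16
Reactants: 23 tributyl(2,2-dimethyl-4,7-dihydro-1,3-dioxepin-5-yl)stannane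
Product: 25 2,2-dimethyl-4,7-dihydro-1,3-dioxepine-5-carboxylic acid, via vinyllithium 24 (not isolated)
Conditions: n-BuLi, THF, −78 °C; CO2, −78 → 0 °C; 0.5 M HCl to pH 4, 0 °C
Reagents that add atoms: carbon dioxide O=C=O
Why: Tin–lithium exchange with retention of alkene geometry, then carboxylation of the vinyllithium, gives the protected form of the (E)-configured side-chain acid.

Step 17
Reactants: 20 8-epi hydroxy α-methylene lactone; 25 2,2-dimethyl-4,7-dihydro-1,3-dioxepine-5-carboxylic acid
Product: 26 C8 ester of 25 with inverted (equatorial) C8–O, α-methylene lactone intact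
Conditions: PPh3 and DIAD premixed in THF at 0 °C, then 25 and 20, 0 → 25 °C
Reagents that add atoms: none
Why: Mitsunobu esterification, in which the carboxylate displaces the axial oxyphosphonium group at C8 by SN2 from the open face and so inverts C8 to the equatorial ester of the target, premixing of phosphine and azodicarboxylate keeping free PPh3 away from the α-methylene lactone.

Step 18
Reactants: 26 acetonide-protected ester
Product: 27 (3aS,4R,6R,7R,7aS)-6-ethenyl-6-methyl-3-methylidene-2-oxo-7-(prop-1-en-2-yl)octahydro-1-benzofuran-4-yl (2E)-4-hydroxy-2-(hydroxymethyl)but-2-enoate (CNP0309506.1)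
Conditions: AcOH–H2O–THF (2:1:1), 25 °C
Reagents that add atoms: none
Why: Mild acid hydrolysis of the seven-membered acetonide releases the two primary alcohols, the ester being E because the diol was cis, and should leave the α-methylene lactone, the allylic ester and the alkenes untouched.

Compound list
1 | (2E)-3-methylpent-2-en-4-yn-1-ol | C#C/C(C)=C/CO | starting material
2 | (2E)-3-methylpenta-2,4-dien-1-ol | C=C/C(C)=C/CO | intermediate
3 | 3-methylbut-3-enoic acid | C=C(C)CC(=O)O | starting material
4 | (2E)-3-methylpenta-2,4-dien-1-yl 3-methylbut-3-enoate | C=C/C(C)=C/COC(=O)CC(C)=C | intermediate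
5 | boron ketene acetal of 4 with the (4S,5S)-diazaborolidine on oxygen, isopropenyl trans to O–B | C=C(C)/C=C(/OB1N(S(=O)(=O)c2cc(cc(c2)C(F)(F)F)C(F)(F)F)[C@@H](c2ccccc2)[C@H](c2ccccc2)N1S(=O)(=O)c1cc(cc(c1)C(F)(F)F)C(F)(F)F)OC/C=C(C)/C=C | intermediate
6 | (2R)-3-ethenyl-3-methyl-2-(prop-1-en-2-yl)pent-4-enoic acid | C=CC(C)(C=C)[C@@H](C(C)=C)C(=O)O | intermediate
7 | (2R)-3-ethenyl-3-methyl-2-(prop-1-en-2-yl)pent-4-en-1-ol | C=CC(C)(C=C)[C@@H](C(C)=C)CO | intermediate
8 | (2R)-3-ethenyl-3-methyl-2-(prop-1-en-2-yl)pent-4-enal | C=CC(C)(C=C)[C@@H](C(C)=C)C=O | intermediate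
9 | methyl levulinate (methyl 4-oxopentanoate) | COC(=O)CCC(C)=O | starting material
10 | methyl (3Z)-4-[(trimethylsilyl)oxy]pent-3-enoate | COC(=O)C/C=C(/C)O[Si](C)(C)C | intermediate
11 | methyl (3R,4S,5R)-3-acetyl-6-ethenyl-4-hydroxy-6-methyl-5-(prop-1-en-2-yl)oct-7-enoate | C=CC(C)(C=C)[C@@H](C(C)=C)[C@H](O)[C@@H](CC(=O)OC)C(C)=O | intermediate
12 | (4R,5S)-4-acetyl-5-[(3R)-4-ethenyl-2,4-dimethylhexa-1,5-dien-3-yl]oxolan-2-one | C=CC(C)(C=C)[C@@H](C(C)=C)[C@@H]1OC(=O)C[C@H]1C(C)=O | intermediate
13 | (4R,5S)-4-{1-[(tert-butyldimethylsilyl)oxy]ethenyl}-5-[(3R)-4-ethenyl-2,4-dimethylhexa-1,5-dien-3-yl]oxolan-2-one | C=CC(C)(C=C)[C@@H](C(C)=C)[C@@H]1OC(=O)C[C@H]1C(=C)O[Si](C)(C)C(C)(C)C | intermediate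
14 | (3aR,6R,7R,7aS)-4-[(tert-butyldimethylsilyl)oxy]-6-ethenyl-6-methyl-7-(prop-1-en-2-yl)-3a,6,7,7a-tetrahydro-1-benzofuran-2(3H)-one | C=C[C@@]1(C)C=C(O[Si](C)(C)C(C)(C)C)[C@@H]2CC(=O)O[C@H]2[C@@H]1C(=C)C | intermediate
15 | lithium enolate of lactone 14 (C11=C12–O–Li) | C=C[C@@]1(C)C=C(O[Si](C)(C)C(C)(C)C)[C@@H]2C=C([O-])O[C@H]2[C@@H]1C(=C)C.[Li+] | intermediate
16 | 14 carrying CH2NMe2 on C11, anti to C8 (Mannich base) | C=C[C@@]1(C)C=C(O[Si](C)(C)C(C)(C)C)[C@@H]2[C@@H](CN(C)C)C(=O)O[C@H]2[C@@H]1C(=C)C | intermediate
17 | trans-fused 8-oxo lactone with CH2NMe2 on C11 | C=C[C@@]1(C)CC(=O)[C@@H]2[C@@H](CN(C)C)C(=O)O[C@H]2[C@@H]1C(=C)C | intermediate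
18 | axial 8-hydroxy lactone with CH2NMe2 on C11 (8-OH cis to the C10 methyl) | C=C[C@@]1(C)C[C@H](O)[C@@H]2[C@@H](CN(C)C)C(=O)O[C@H]2[C@@H]1C(=C)C | intermediate
19 | trimethylammonium iodide of 18 | C=C[C@@]1(C)C[C@H](O)[C@@H]2[C@@H](C[N+](C)(C)C)C(=O)O[C@H]2[C@@H]1C(=C)C.[I-] | intermediate
20 | axial 8-hydroxy α-methylene lactone (8-epi alcohol) | C=C[C@@]1(C)C[C@H](O)[C@@H]2C(=C)C(=O)O[C@H]2[C@@H]1C(=C)C | intermediate
21 | but-2-yne-1,4-diol | OCC#CCO | starting material
22 | (2E)-2-(tributylstannyl)but-2-ene-1,4-diol | OC/C=C(\CO)[Sn](CCCC)(CCCC)CCCC | intermediate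
23 | tributyl(2,2-dimethyl-4,7-dihydro-1,3-dioxepin-5-yl)stannane | CC1(C)OCC=C(CO1)[Sn](CCCC)(CCCC)CCCC | intermediate
24 | (2,2-dimethyl-4,7-dihydro-1,3-dioxepin-5-yl)lithium | CC1(C)OCC=C([Li])CO1 | intermediate
25 | 2,2-dimethyl-4,7-dihydro-1,3-dioxepine-5-carboxylic acid | CC1(C)OCC=C(CO1)C(=O)O | intermediate
26 | equatorial C8 ester of 25 on the α-methylene lactone (acetonide of the target) | C=C[C@@]1(C)C[C@@H](OC(=O)C3=CCOC(C)(C)OC3)[C@@H]2C(=C)C(=O)O[C@H]2[C@@H]1C(=C)C | intermediate
27 | (3aS,4R,6R,7R,7aS)-6-ethenyl-6-methyl-3-methylidene-2-oxo-7-(prop-1-en-2-yl)octahydro-1-benzofuran-4-yl (2E)-4-hydroxy-2-(hydroxymethyl)but-2-enoate | C=C[C@@]1(C)C[C@@H](OC(=O)/C(=C/CO)CO)[C@@H]2C(=C)C(=O)O[C@H]2[C@@H]1C(=C)C | target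

Total step count: 18. Longest linear sequence: 14 (steps 1–5, 7–13, 17, 18). Steps 6 and 14–16 are side branches.

Steps most likely to fail

Step 9. The catalyst may distinguish the diastereotopic vinyl groups poorly, or closure onto the hindered 1,1-disubstituted enol ether may stall through decomposition of the alkylidene by traces of ketone or moisture. Fallback: setting out from 13, the ring would be closed under substrate control with the second-generation Grubbs catalyst RuCl2(H2IMes)(PCy3)(CHPh) in toluene at 60 °C, ring-closing metathesis of silyl enol ethers at ruthenium being established chemistry. This gives up catalyst control: 14 would be formed beside its C10 epimer, the (6S)-configured bicyclic silyl enol ether F1, which is removed by chromatography, and the route is rejoined at 14.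

Step 7. Facial selectivity at C6 or simple diastereoselection at C7 may be poor, and the enolisable aldehyde may epimerise at C5 on the Lewis acid. Fallback: setting out from 8, the two centres would be set by reagent control in an Evans syn-aldol reaction. The imide (4R)-4-benzyl-3-(4-methoxy-4-oxobutanoyl)-1,3-oxazolidin-2-one F2 (from (R)-4-benzyl-1,3-oxazolidin-2-one, n-BuLi and methyl 4-chloro-4-oxobutanoate) is enolised with Bu2BOTf and i-Pr2NEt in CH2Cl2 at −78 °C and added to 8. The syn-aldol imide F3 should lactonise on work-up or with PPTS to the trans lactone imide F4. LiOH and H2O2 in THF–H2O at 0 °C then cleave the auxiliary to the lactone carboxylic acid F5; (COCl)2 with catalytic DMF gives the acid chloride F6, and Me2CuLi in Et2O at −78 °C converts this into the methyl ketone, so that the route is rejoined at 12.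

Step 17. E2 elimination of the axial oxyphosphonium group, which has anti-periplanar hydrogens at C7 and C9, may outrun substitution. Fallback: setting out from 17, the ketone would be reduced under thermodynamic control with SmI2 and i-PrOH in THF (−78 → 0 °C), where the ketyl is protonated to place the hydroxyl equatorial, away from the axial C10 methyl, giving the equatorial amino alcohol F7. Methylation with MeI and elimination with aq. NaHCO3, through the trimethylammonium iodide F8, would give the equatorial hydroxy α-methylene lactone F9. Steglich esterification of F9 with 25 (EDC·HCl, DMAP, CH2Cl2) proceeds with retention, and the route is rejoined at 26.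

Further compounds
F1 | step 9 | C10 epimer of 14, (3aR,6S,7R,7aS)-configured bicyclic silyl enol ether | C=C[C@]1(C)C=C(O[Si](C)(C)C(C)(C)C)[C@@H]2CC(=O)O[C@H]2[C@@H]1C(=C)C
F2 | step 7 | (4R)-4-benzyl-3-(4-methoxy-4-oxobutanoyl)-1,3-oxazolidin-2-one | COC(=O)CCC(=O)N1[C@H](Cc2ccccc2)COC1=O
F3 | step 7 | syn-aldol imide (open form, C6–OH and C7 carboximide) | C=CC(C)(C=C)[C@@H](C(C)=C)[C@H](O)[C@@H](CC(=O)OC)C(=O)N1[C@H](Cc2ccccc2)COC1=O
F4 | step 7 | trans lactone carrying the oxazolidinone carboximide on C7 | C=CC(C)(C=C)[C@@H](C(C)=C)[C@@H]1OC(=O)C[C@H]1C(=O)N1[C@H](Cc2ccccc2)COC1=O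
F5 | step 7 | trans lactone C7 carboxylic acid | C=CC(C)(C=C)[C@@H](C(C)=C)[C@@H]1OC(=O)C[C@H]1C(=O)O
F6 | step 7 | trans lactone C7 carbonyl chloride | C=CC(C)(C=C)[C@@H](C(C)=C)[C@@H]1OC(=O)C[C@H]1C(Cl)=O
F7 | step 17 | equatorial 8-hydroxy lactone with CH2NMe2 on C11 (C8 epimer of 18) | C=C[C@@]1(C)C[C@@H](O)[C@@H]2[C@@H](CN(C)C)C(=O)O[C@H]2[C@@H]1C(=C)C
F8 | step 17 | trimethylammonium iodide of F7 | C=C[C@@]1(C)C[C@@H](O)[C@@H]2[C@@H](C[N+](C)(C)C)C(=O)O[C@H]2[C@@H]1C(=C)C.[I-]
F9 | step 17 | equatorial 8-hydroxy α-methylene lactone (C8 epimer of 20) | C=C[C@@]1(C)C[C@@H](O)[C@@H]2C(=C)C(=O)O[C@H]2[C@@H]1C(=C)C
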